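**Retrosynthetic overview**
1. Target 28 ⇐ selective O‑acetylation and CAN unmasking of dimethyl ether 25 ⇐ Wittig isopropylidenation of δ‑keto acid 24.
2. 24 ⇐ Birch reduction of the anisole ring of tricycle 21 and oxidative excision of the resulting enone (the anisole ring is a latent δ‑keto acid; the CH centre next to the ketone is set thermodynamically).
3. 21 ⇐ cationic cyclialkylation of cyclohexanol 19 (closes the second carbocycle, sets the angular methyl and the trans ring fusion).
4. 19 ⇐ two conjugate additions to the prochiral dienone 12: a catalytic desymmetrising addition (quaternary centre and adjacent CH), then a cuprate methylation.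
5. 12 ⇐ annulation of aldehyde 9 (from 2,6‑dimethylphenol via benzyl bromide 5) with butynone. Ring order: arylmethyl‑bearing cyclohexane first, then the second decalin ring; the third (aromatic) ring is cleaved at the end.

Assumption: the antipode of the ferrocenyl diphosphine in step 6 is chosen by one screening run so that the shown enantiomer forms; minor epimers at centres that are erased later (C6 of 16, C2 of 18, C1 and C2 of 19) are carried through.

**Step 1**
Reactants: 1 2,6-dimethylphenol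
Product: 2 2,6-dimethylcyclohexa-2,5-diene-1,4-dione
Conditions: O2 (1 atm), Co(salen) (5 mol %), DMF, 25 °C
Reagents that add atoms: dioxygen O=O
Why: salcomine-catalysed aerobic para-oxidation of a 2,6-dialkylphenol to the p-benzoquinone (phenol oxidation, no stereocentre).

**Step 2**
Reactants: 2
Product: 4 2,5-dimethoxy-1,3-dimethylbenzene, via hydroquinone 3 (not isolated)
Conditions: Na2S2O4, H2O/THF; then NaOH, Me2SO4, Bu4NBr (cat.), 25 °C
Reagents that add atoms: dimethyl sulfate COS(=O)(=O)OC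
Why: dithionite reduction of the quinone followed by Williamson O-methylation of both phenols.

**Step 3**
Reactants: 4
Product: 5 1-(bromomethyl)-2,5-dimethoxy-3-methylbenzene
Conditions: NBS (1.0 equiv), AIBN (cat.), PhCF3, 80 °C
Reagents that add atoms: N-bromosuccinimide O=C1CCC(=O)N1Br
Why: Wohl–Ziegler benzylic bromination, where the two methyl groups are equivalent so mono-bromination gives one product.

**Step 4**
Reactants: 5; 6 propanal
Product: 9 3-(2,5-dimethoxy-3-methylphenyl)-2-methylpropanal (racemic), via aldimine 7 (not isolated), via alkylated aldimine 8 (not isolated)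
Conditions: 6, cyclohexylamine, MgSO4, Et2O; LDA, THF, −78 °C, then 5, −78 → 0 °C; aq. oxalic acid, 25 °C
Reagents that add atoms: none
Why: Stork metalloenamine (aza-enolate) alkylation of the propanal imine with the reactive benzylic bromide, then imine hydrolysis; the stereocentre is racemic and becomes the prochiral quaternary carbon of 12.

**Step 5**
Reactants: 9; 10 but-3-yn-2-one
Product: 12 4-[(2,5-dimethoxy-3-methylphenyl)methyl]-4-methylcyclohexa-2,5-dien-1-one, via keto-enal 11 (not isolated)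
Conditions: Triton B (cat.), t-BuOH/THF, 0 → 60 °C
Reagents that add atoms: none
Why: Michael addition of the α-branched aldehyde enolate to the ynone followed by intramolecular aldol condensation (Robinson-type annulation at the dienone oxidation level) gives the achiral, prochiral 4,4-disubstituted cyclohexadienone.

**Step 6 (key step)**
Reactants: 12; 13 1-(2-bromoethyl)-3-methoxybenzene
Product: 16 (4S,5S,6S)-4-[(2,5-dimethoxy-3-methylphenyl)methyl]-5-[2-(3-methoxyphenyl)ethyl]-4,6-dimethylcyclohex-2-en-1-one, via Grignard reagent 14 (not isolated), via magnesium dienolate 15 (not isolated)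
Conditions: 13, Mg, Et2O; 12, CuBr·SMe2 (5 mol %), the appropriate enantiomer of Josiphos (6 mol %), t-BuOMe, −78 °C; then MeI, DMPU, −78 → 0 °C
Reagents that add atoms: iodomethane CI
Why: Cu-catalysed asymmetric conjugate addition desymmetrises the dienone, the chiral Cu–diphosphine choosing one enantiotopic enone arm while the alkyl group enters anti to the bulky arylmethyl group (sets the quaternary centre and the adjacent CH), and the cross-conjugated dienolate is then C-methylated regiospecifically (this methyl-bearing centre is erased in step 9).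

**Step 7**
Reactants: 16
Product: 18 (2S,3S,4S,5S)-4-[(2,5-dimethoxy-3-methylphenyl)methyl]-3-[2-(3-methoxyphenyl)ethyl]-2,4,5-trimethylcyclohexan-1-one, via trimethylsilyl enol ether 17 (not isolated)
Conditions: MeLi, CuI, Et2O, −20 °C; TMSCl, 16, −78 → −20 °C; then 1 M HCl
Reagents that add atoms: methyllithium [Li]C
Why: TMSCl-accelerated Gilman cuprate 1,4-addition, where in the half-chair with both large groups pseudo-equatorial the quaternary methyl is pseudo-axial and axial attack anti to it places the new methyl cis to the arylmethyl group.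

**Step 8**
Reactants: 18
Product: 19 (2S,3S,4S,5S)-4-[(2,5-dimethoxy-3-methylphenyl)methyl]-3-[2-(3-methoxyphenyl)ethyl]-2,4,5-trimethylcyclohexan-1-ol (C1 epimers)
Conditions: NaBH4, MeOH, 0 °C
Reagents that add atoms: none
Why: borohydride reduction turns the ketone into the cation precursor; the carbinol configuration is irrelevant.

**Step 9**
Reactants: 19
Product: 21 (1S,2S,4aR,10aR)-1-[(2,5-dimethoxy-3-methylphenyl)methyl]-7-methoxy-1,2,4a-trimethyl-1,2,3,4,4a,9,10,10a-octahydrophenanthrene, via cyclohexene 20 (not isolated)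
Conditions: MeSO3H (5 equiv), CH2Cl2, 0 → 25 °C
Reagents that add atoms: none
Why: Bogert–Cook-type cationic cyclialkylation (intramolecular Friedel–Crafts), in which ionisation and a 1,2-hydride shift give the tertiary cation that is trapped para to OMe through a chair transition state with the tether equatorial, giving the trans-fused ring with the new angular methyl syn to the axial quaternary methyl as in classical podocarpane syntheses.

**Step 10**
Reactants: 21
Product: 23 (4aR,4bS,7S,8S,8aR)-8-[(2,5-dimethoxy-3-methylphenyl)methyl]-4b,7,8-trimethyl-4,4a,4b,5,6,7,8,8a,9,10-decahydrophenanthren-2(3H)-one, via Birch dienol ether 22 (not isolated)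
Conditions: Li (6 equiv), NH3(l)/THF/t-BuOH, −78 → −33 °C, NH4Cl; then 2 M HCl, MeOH/THF, 50 °C
Reagents that add atoms: water O
Why: Birch reduction dearomatises the 3,4-dialkylanisole ring selectively (the 2,6-dialkyl-1,4-dimethoxybenzene would need protonation at an alkyl-bearing carbon and reacts far more slowly), and acid hydrolysis with conjugation gives the enone.

**Step 11**
Reactants: 23
Product: 24 3-[(1S,4aR,5S,6S,8aR)-5-[(2,5-dimethoxy-3-methylphenyl)methyl]-5,6,8a-trimethyl-2-oxodecahydronaphthalen-1-yl]propanoic acid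
Conditions: KMnO4 (5 mol %), NaIO4 (6 equiv), t-BuOH/H2O (pH 8), 25 °C; then H3O+
Reagents that add atoms: sodium periodate [Na+].[O-]I(=O)(=O)=O; water O
Why: Lemieux–von Rudloff cleavage of the enone C=C with loss of one carbon as CO2 unveils the δ-keto acid, and the CH centre α to the new ketone equilibrates to the equatorial (friedelin-like) configuration the target needs.

**Step 12**
Reactants: 24
Product: 25 3-[(1S,4aR,5S,6S,8aR)-5-[(2,5-dimethoxy-3-methylphenyl)methyl]-5,6,8a-trimethyl-2-(propan-2-ylidene)decahydronaphthalen-1-yl]propanoic acid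
Conditions: i-PrPPh3I (4 equiv), n-BuLi (3.9 equiv), THF, 0 °C; then 24, 0 → 66 °C; H3O+
Reagents that add atoms: isopropyltriphenylphosphonium iodide CC(C)[P+](c1ccccc1)(c1ccccc1)c1ccccc1.[I-]
Why: Wittig olefination of the ketone (substrate as its carboxylate) with isopropylidenetriphenylphosphorane builds the tetrasubstituted exocyclic alkene without changing the stereocentres.

**Step 13**
Reactants: 25
Product: 27 3-[(1S,4aR,5S,6S,8aR)-5-[(2,5-dihydroxy-3-methylphenyl)methyl]-5,6,8a-trimethyl-2-(propan-2-ylidene)decahydronaphthalen-1-yl]propanoic acid, via benzoquinone 26 (not isolated)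
Conditions: CAN (2.5 equiv), MeCN/H2O, 0 °C; then aq. Na2S2O4, EtOAc, 25 °C
Reagents that add atoms: water O
Why: CAN oxidative demethylation of the 1,4-dimethoxyarene to the quinone and dithionite reduction give the free hydroquinone, as in avarol-type endgames.

**Step 14**
Reactants: 27
Product: 28 3-[(1S,4aR,5S,6S,8aR)-5-[(5-acetyloxy-2-hydroxy-3-methylphenyl)methyl]-5,6,8a-trimethyl-2-(propan-2-ylidene)decahydronaphthalen-1-yl]propanoic acid (CNP0144688.1)
Conditions: Ac2O (1.05 equiv), pyridine, CH2Cl2, 0 °C; aqueous work-up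
Reagents that add atoms: acetic anhydride CC(=O)OC(C)=O
Why: site-selective acylation of the unhindered phenol, since the other OH is flanked by the methyl and the neopentyl-type benzyl substituent, and any mixed anhydride of the acid hydrolyses on work-up.

**Compound list**
1 | 2,6-dimethylphenol | Cc1cccc(C)c1O | starting material
2 | 2,6-dimethylcyclohexa-2,5-diene-1,4-dione | CC1=CC(=O)C=C(C)C1=O | intermediate
3 | 2,6-dimethylbenzene-1,4-diol | Cc1cc(O)cc(C)c1O | intermediate
4 | 2,5-dimethoxy-1,3-dimethylbenzene | COc1cc(C)c(OC)c(C)c1 | intermediate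
5 | 1-(bromomethyl)-2,5-dimethoxy-3-methylbenzene | COc1cc(C)c(OC)c(CBr)c1 | intermediate
6 | propanal | CCC=O | starting material
7 | N-cyclohexylpropan-1-imine | CCC=NC1CCCCC1 | intermediate
8 | N-cyclohexyl-3-(2,5-dimethoxy-3-methylphenyl)-2-methylpropan-1-imine (racemic) | COc1cc(C)c(OC)c(CC(C)C=NC2CCCCC2)c1 | intermediate
9 | 3-(2,5-dimethoxy-3-methylphenyl)-2-methylpropanal (racemic) | COc1cc(C)c(OC)c(CC(C)C=O)c1 | intermediate
10 | but-3-yn-2-one | CC(=O)C#C | starting material
11 | 2-[(2,5-dimethoxy-3-methylphenyl)methyl]-2-methyl-5-oxohex-3-enal (E/Z, racemic) | COc1cc(C)c(OC)c(CC(C)(C=O)C=CC(C)=O)c1 | intermediate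
12 | 4-[(2,5-dimethoxy-3-methylphenyl)methyl]-4-methylcyclohexa-2,5-dien-1-one (achiral, prochiral) | COc1cc(C)c(OC)c(CC2(C)C=CC(=O)C=C2)c1 | intermediate
13 | 1-(2-bromoethyl)-3-methoxybenzene | COc1cccc(CCBr)c1 | starting material
14 | [2-(3-methoxyphenyl)ethyl]magnesium bromide | COc1cccc(CC[Mg]Br)c1 | intermediate
15 | bromomagnesium cross-conjugated dienolate of the 1,4-adduct (side chain trans to arylmethyl) | COc1cc(C)c(OC)c(C[C@]2(C)[C@@H](CCc3cccc(OC)c3)C=C(O[Mg]Br)C=C2)c1 | intermediate
16 | (4S,5S,6S)-4-[(2,5-dimethoxy-3-methylphenyl)methyl]-5-[2-(3-methoxyphenyl)ethyl]-4,6-dimethylcyclohex-2-en-1-one (C5 chain trans to arylmethyl; major C6 epimer) | COc1cc(C)c(OC)c(C[C@]2(C)[C@@H](CCc3cccc(OC)c3)[C@H](C)C(=O)C=C2)c1 | intermediate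
17 | trimethylsilyl enol ether of 18 (C1=C6 enol ether; stereocentres as in 18) | COc1cc(C)c(OC)c(C[C@]2(C)[C@@H](CCc3cccc(OC)c3)[C@H](C)C(O[Si](C)(C)C)=C[C@@H]2C)c1 | intermediate
18 | (2S,3S,4S,5S)-4-[(2,5-dimethoxy-3-methylphenyl)methyl]-3-[2-(3-methoxyphenyl)ethyl]-2,4,5-trimethylcyclohexan-1-one (5-Me cis to arylmethyl) | COc1cc(C)c(OC)c(C[C@]2(C)[C@@H](CCc3cccc(OC)c3)[C@H](C)C(=O)C[C@@H]2C)c1 | intermediate
19 | (2S,3S,4S,5S)-4-[(2,5-dimethoxy-3-methylphenyl)methyl]-3-[2-(3-methoxyphenyl)ethyl]-2,4,5-trimethylcyclohexan-1-ol (C1 epimer mixture) | COc1cc(C)c(OC)c(C[C@]2(C)[C@@H](CCc3cccc(OC)c3)[C@H](C)C(O)C[C@@H]2C)c1 | intermediate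
20 | (4S,5S,6S)-5-[(2,5-dimethoxy-3-methylphenyl)methyl]-6-[2-(3-methoxyphenyl)ethyl]-1,4,5-trimethylcyclohex-1-ene | COc1cc(C)c(OC)c(C[C@]2(C)[C@@H](CCc3cccc(OC)c3)C(C)=CC[C@@H]2C)c1 | intermediate
21 | (1S,2S,4aR,10aR)-1-[(2,5-dimethoxy-3-methylphenyl)methyl]-7-methoxy-1,2,4a-trimethyl-1,2,3,4,4a,9,10,10a-octahydrophenanthrene (trans-fused) | COc1cc(C)c(OC)c(C[C@]2(C)[C@H]3CCc4cc(OC)ccc4[C@]3(C)CC[C@@H]2C)c1 | intermediate
22 | (1S,2S,4aR,10aR)-1-[(2,5-dimethoxy-3-methylphenyl)methyl]-7-methoxy-1,2,4a-trimethyl-1,2,3,4,4a,5,8,9,10,10a-decahydrophenanthrene | COc1cc(C)c(OC)c(C[C@]2(C)[C@H]3CCC4=C(CC=C(OC)C4)[C@]3(C)CC[C@@H]2C)c1 | intermediate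
23 | (4aR,4bS,7S,8S,8aR)-8-[(2,5-dimethoxy-3-methylphenyl)methyl]-4b,7,8-trimethyl-4,4a,4b,5,6,7,8,8a,9,10-decahydrophenanthren-2(3H)-one | COc1cc(C)c(OC)c(C[C@]2(C)[C@H]3CCC4=CC(=O)CC[C@H]4[C@]3(C)CC[C@@H]2C)c1 | intermediate
24 | 3-[(1S,4aR,5S,6S,8aR)-5-[(2,5-dimethoxy-3-methylphenyl)methyl]-5,6,8a-trimethyl-2-oxodecahydronaphthalen-1-yl]propanoic acid | COc1cc(C)c(OC)c(C[C@]2(C)[C@H]3CCC(=O)[C@@H](CCC(=O)O)[C@]3(C)CC[C@@H]2C)c1 | intermediate
25 | 3-[(1S,4aR,5S,6S,8aR)-5-[(2,5-dimethoxy-3-methylphenyl)methyl]-5,6,8a-trimethyl-2-(propan-2-ylidene)decahydronaphthalen-1-yl]propanoic acid | COc1cc(C)c(OC)c(C[C@]2(C)[C@H]3CCC(=C(C)C)[C@@H](CCC(=O)O)[C@]3(C)CC[C@@H]2C)c1 | intermediate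
26 | 3-[(1S,4aR,5S,6S,8aR)-5,6,8a-trimethyl-5-[(5-methyl-3,6-dioxocyclohexa-1,4-dien-1-yl)methyl]-2-(propan-2-ylidene)decahydronaphthalen-1-yl]propanoic acid | CC1=CC(=O)C=C(C[C@]2(C)[C@H]3CCC(=C(C)C)[C@@H](CCC(=O)O)[C@]3(C)CC[C@@H]2C)C1=O | intermediate
27 | 3-[(1S,4aR,5S,6S,8aR)-5-[(2,5-dihydroxy-3-methylphenyl)methyl]-5,6,8a-trimethyl-2-(propan-2-ylidene)decahydronaphthalen-1-yl]propanoic acid | Cc1cc(O)cc(C[C@]2(C)[C@H]3CCC(=C(C)C)[C@@H](CCC(=O)O)[C@]3(C)CC[C@@H]2C)c1O | intermediate
28 | 3-[(1S,4aR,5S,6S,8aR)-5-[(5-acetyloxy-2-hydroxy-3-methylphenyl)methyl]-5,6,8a-trimethyl-2-(propan-2-ylidene)decahydronaphthalen-1-yl]propanoic acid | CC(=O)Oc1cc(C)c(O)c(C[C@]2(C)[C@H]3CCC(=C(C)C)[C@@H](CCC(=O)O)[C@]3(C)CC[C@@H]2C)c1 | target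

**Totals**
Total step count: 14. Longest linear sequence: 14 steps (1 → 28); bromide 13 enters without a separate isolated step.

**Three steps most likely to fail**

Step 6. The face selectivity (methyl versus arylmethyl on the prochiral carbon) may be only moderate, and a functionalised Grignard with a dienone is demanding for Cu catalysis. The fallback sets out from 12 and comes back at 18. A Rh(I)/chiral-diene-catalysed Hayashi–Miyaura conjugate alkenylation of 12 with (E)-2-(3-methoxyphenyl)ethenylboronic acid gives the styryl enone F1; its face and arm selectivity are under stronger catalyst control with an sp2 nucleophile. LDA/MeI methylates the only enolisable α-position to give the methylated styryl enone F2. Me2CuLi adds to the remaining enone to give the styryl ketone F3. Hydrogenation of the styrene (H2, Pd/C, EtOAc) then delivers 18.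

Step 9. The cyclisation relies on acid ionisation of a secondary alcohol and a hydride shift; it may give cis-fused or rearranged products, or attack by the electron-rich dimethoxyarene. The fallback sets out from 18 and comes back at 21. The ketone is converted with Tf2O and 2,6-di-tert-butyl-4-methylpyridine into the more substituted enol triflate F4, which is reduced with Pd(OAc)2/PPh3/HCO2H/Bu3N to the isolated alkene 20. The ring is then closed by Co(salen)-catalysed hydrogen-atom-transfer/radical–polar-crossover hydroarylation (N-fluoro-2,4,6-trimethylpyridinium salt, (Me2SiH)2O), which forms the tertiary cation regiospecifically under neutral conditions and gives 21.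

Step 12. Wittig isopropylidenation of an α-branched ketone next to a quaternary centre may stall through enolisation. The fallback sets out from 24 and comes back at 25. Esterification with TMSCHN2 gives the keto methyl ester F5; McMurry reductive cross-coupling with excess acetone (TiCl4, Zn, pyridine, THF, reflux) gives the isopropylidene methyl ester F6; saponification (LiOH, THF/H2O) returns 25.

**Further compounds**
F1 | step 6 | 4-[(2,5-dimethoxy-3-methylphenyl)methyl]-5-[(E)-2-(3-methoxyphenyl)ethenyl]-4-methylcyclohex-2-en-1-one (alkenyl group trans to arylmethyl) | COc1cc(C)c(OC)c(C[C@]2(C)[C@@H](/C=C/c3cccc(OC)c3)CC(=O)C=C2)c1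
F2 | step 6 | 4-[(2,5-dimethoxy-3-methylphenyl)methyl]-5-[(E)-2-(3-methoxyphenyl)ethenyl]-4,6-dimethylcyclohex-2-en-1-one | COc1cc(C)c(OC)c(C[C@]2(C)[C@@H](/C=C/c3cccc(OC)c3)[C@H](C)C(=O)C=C2)c1
F3 | step 6 | 4-[(2,5-dimethoxy-3-methylphenyl)methyl]-3-[(E)-2-(3-methoxyphenyl)ethenyl]-2,4,5-trimethylcyclohexan-1-one | COc1cc(C)c(OC)c(C[C@]2(C)[C@@H](/C=C/c3cccc(OC)c3)[C@H](C)C(=O)C[C@@H]2C)c1
F4 | step 9 | 4-[(2,5-dimethoxy-3-methylphenyl)methyl]-3-[2-(3-methoxyphenyl)ethyl]-2,4,5-trimethylcyclohex-1-en-1-yl trifluoromethanesulfonate | COc1cc(C)c(OC)c(C[C@]2(C)[C@@H](CCc3cccc(OC)c3)C(C)=C(OS(=O)(=O)C(F)(F)F)C[C@@H]2C)c1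
F5 | step 12 | methyl 3-[(1S,4aR,5S,6S,8aR)-5-[(2,5-dimethoxy-3-methylphenyl)methyl]-5,6,8a-trimethyl-2-oxodecahydronaphthalen-1-yl]propanoate | COc1cc(C)c(OC)c(C[C@]2(C)[C@H]3CCC(=O)[C@@H](CCC(=O)OC)[C@]3(C)CC[C@@H]2C)c1
F6 | step 12 | methyl 3-[(1S,4aR,5S,6S,8aR)-5-[(2,5-dimethoxy-3-methylphenyl)methyl]-5,6,8a-trimethyl-2-(propan-2-ylidene)decahydronaphthalen-1-yl]propanoate | COc1cc(C)c(OC)c(C[C@]2(C)[C@H]3CCC(=C(C)C)[C@@H](CCC(=O)OC)[C@]3(C)CC[C@@H]2C)c1
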